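**Plan**

Numbering used throughout: ring C1 (stereocentre) to C14, with C2 the ring CH2 next to C1; ring alkenes C3=C4 (CH2OH on C4), C7=C8 and C11=C12; side chain C1'(Me)=C2'H–C3'H2–C4'H=C5'Me2 on C1.
Enabling feature: C1–C2 is the central σ-bond of a 1,5-diene (C2'=C1'–C1–C2–C3=C4), with C2 allylic to the ring C3=C4 alkene and C1 allylic to the exocyclic C1'=C2' alkene. The retrosynthesis cuts this bond as the reverse of a [2,3]-sigmatropic shift of a sulfonium ylide: sulfur is placed between C2 and C2', which gives a temporary 17-membered thiacycle (S, C2', C1', C1, C14 … C2) with a C1=C1' alkene.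
The thiacycle is cut at S–C2 (thiolate + allylic chloride), the linear C25 chain at C9–C10 (allylic sulfone anion + allylic bromide), the C10–C5' fragment at C2'–C3' (allylation) back to nerol, and the C2–C9 fragment at C4–C5 (organocopper + ynoate).
Forward: nerol → sulfone → C2' enal → allylation and cross-metathesis (east fragment 7); ynoate carbocupration → west bromide 18; sulfone coupling, desulfonylation, OH → SAc at C2', OTBS → Cl at C2; the thiolate closes the 17-membered ring; S-methylation, ylide formation and [2,3] shift contract it to the 14-membered carbocycle; desilylation and reductive C–S cleavage finish.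
Stereochemistry: C2'–OH (S) from a Keck allylation is inverted to C2'–S (R) by a Mitsunobu reaction and transferred to C1 (R) in the key step, which also sets the (E)-C1'=C2' alkene; C11=C12 (Z) comes from nerol, C7=C8 and C1=C1' (E) from selenium dioxide oxidation of (E)-methyl groups, and the C3=C4 geometry from syn-carbocupration.

Key step: step 19

Assumption: nerol is used as the pure (2Z)-isomer and silyl ether 8 is bought (otherwise one silylation of propargyl alcohol); the sulfonyl-bearing carbon of 20 and the methylsulfanyl-bearing carbon of 29 and 30 are epimer mixtures that converge when sulfur is removed.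

**Route**

Step 1
Reactants: 1 nerol
Product: 2 neryl bromide
Conditions: PBr3 (0.4 equiv), Et2O, −10 °C
Reagents that add atoms: phosphorus tribromide, BrP(Br)Br
Why: SN2 bromination of the primary allylic alcohol through its phosphite ester at low temperature should proceed without allylic transposition or loss of the (Z)-geometry.

Step 2
Reactants: 2 neryl bromide
Product: 3 neryl phenyl sulfone
Conditions: PhSO2Na, DMF, rt
Reagents that add atoms: sodium benzenesulfinate, [Na+].[O-]S(=O)c1ccccc1
Why: S-alkylation of the sulfinate by SN2 at the primary allylic bromide gives the allylic sulfone that later acts as the C10 nucleophile and deactivates the C11=C12 alkene towards the next oxidation.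

Step 3
Reactants: 3 neryl phenyl sulfone
Product: 4 (2E,6Z)-2,6-dimethyl-8-(phenylsulfonyl)octa-2,6-dien-1-ol
Conditions: SeO2 (cat.), t-BuOOH, salicylic acid (cat.), CH2Cl2, rt
Reagents that add atoms: tert-butyl hydroperoxide, CC(C)(C)OO (oxygen relayed by catalytic selenium dioxide, O=[Se]=O)
Why: Riley oxidation (ene reaction, then [2,3] shift of the allylseleninic acid) should hydroxylate the (E)-methyl group of the electron-rich terminal alkene selectively, giving the (E)-C1=C1' alkene with C2' as CH2OH.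

Step 4
Reactants: 4 (2E,6Z)-2,6-dimethyl-8-(phenylsulfonyl)octa-2,6-dien-1-ol
Product: 5 (2E,6Z)-2,6-dimethyl-8-(phenylsulfonyl)octa-2,6-dienal
Conditions: MnO2, CH2Cl2, rt
Reagents that add atoms: none
Why: Manganese dioxide oxidation of the primary allylic alcohol should give the enal without affecting the sulfone or either alkene geometry.

Step 5
Reactants: 5 (2E,6Z)-2,6-dimethyl-8-(phenylsulfonyl)octa-2,6-dienal
Product: 6 (4S,5E,9Z)-5,9-dimethyl-11-(phenylsulfonyl)undeca-1,5,9-trien-4-ol
Conditions: allylSnBu3, (S)-BINOL (20 mol %), Ti(OiPr)4 (10 mol %), 4 Å MS, CH2Cl2, −20 °C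
Reagents that add atoms: allyltributylstannane, C=CC[Sn](CCCC)(CCCC)CCCC
Why: Keck asymmetric allylation, in which the (S)-BINOL–titanium Lewis acid directs allyl transfer to the Si face of the α-methyl enal, should set the (S)-carbinol centre at C2'.

Step 6
Reactants: 6 (4S,5E,9Z)-5,9-dimethyl-11-(phenylsulfonyl)undeca-1,5,9-trien-4-ol
Product: 7 (5S,6E,10Z)-2,6,10-trimethyl-12-(phenylsulfonyl)dodeca-2,6,10-trien-5-ol (east fragment)
Conditions: 2-methylbut-2-ene (excess), Grubbs second-generation catalyst (5 mol %), CH2Cl2, 40 °C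
Reagents that add atoms: 2-methylbut-2-ene, CC=C(C)C
Why: Olefin cross-metathesis with excess 2-methylbut-2-ene should convert the monosubstituted vinyl group into the prenyl terminus, the two trisubstituted alkenes being too hindered to engage the ruthenium carbene.

Step 7
Reactants: 8 tert-butyl(diphenyl)(prop-2-yn-1-yloxy)silane
Product: 10 methyl 4-[(tert-butyldiphenylsilyl)oxy]but-2-ynoate, via lithium acetylide 9 (not isolated)
Conditions: n-BuLi, THF, −78 °C; then ClCO2Me, −78 → 0 °C
Reagents that add atoms: methyl chloroformate, COC(=O)Cl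
Why: Deprotonation of the terminal alkyne and C-acylation of the lithium acetylide with the chloroformate should give the ynoate acceptor.

Step 8
Reactants: 11 5-bromo-2-methylpent-2-ene; 10 methyl 4-[(tert-butyldiphenylsilyl)oxy]but-2-ynoate
Product: 14 methyl (2Z)-3-{[(tert-butyldiphenylsilyl)oxy]methyl}-7-methylocta-2,6-dienoate, via Grignard reagent 12 (not isolated), via organocopper reagent 13 (not isolated)
Conditions: Mg, THF; CuBr·SMe2 (1 equiv), THF, −78 → −40 °C; then 10, −78 °C; NH4Cl quench at −78 °C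
Reagents that add atoms: none
Why: Syn-carbocupration of the ynoate (conjugate addition of the organocopper reagent, then protonation of the alkenylcopper with retention at −78 °C) should place the C5 chain cis to H, so that the ester carbon (C2) and the CH2OTBDPS group end up cis on the C3=C4 alkene.

Step 9
Reactants: 14 methyl (2Z)-3-{[(tert-butyldiphenylsilyl)oxy]methyl}-7-methylocta-2,6-dienoate
Product: 15 (2Z)-3-{[(tert-butyldiphenylsilyl)oxy]methyl}-7-methylocta-2,6-dien-1-ol
Conditions: DIBAL-H, CH2Cl2, −78 °C; Rochelle salt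
Reagents that add atoms: none
Why: DIBAL-H should reduce the unsaturated ester to the primary allylic alcohol by 1,2-hydride delivery without affecting the alkene geometry or the silyl ether.

Step 10
Reactants: 15 (2Z)-3-{[(tert-butyldiphenylsilyl)oxy]methyl}-7-methylocta-2,6-dien-1-ol
Product: 16 (2Z)-1-[(tert-butyldimethylsilyl)oxy]-3-{[(tert-butyldiphenylsilyl)oxy]methyl}-7-methylocta-2,6-diene
Conditions: TBSCl, imidazole, CH2Cl2, 0 °C → rt
Reagents that add atoms: tert-butyldimethylsilyl chloride, CC(C)(C)[Si](C)(C)Cl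
Why: Silylation distinguishes the C2 oxygen (acid-labile TBS) from the C4 hydroxymethyl oxygen (TBDPS) for the later selective unmasking.

Step 11
Reactants: 16 (2Z)-1-[(tert-butyldimethylsilyl)oxy]-3-{[(tert-butyldiphenylsilyl)oxy]methyl}-7-methylocta-2,6-diene
Product: 17 (2E,6Z)-8-[(tert-butyldimethylsilyl)oxy]-6-{[(tert-butyldiphenylsilyl)oxy]methyl}-2-methylocta-2,6-dien-1-ol
Conditions: SeO2 (cat.), t-BuOOH, salicylic acid (cat.), CH2Cl2, 0 °C → rt
Reagents that add atoms: tert-butyl hydroperoxide, CC(C)(C)OO (oxygen relayed by catalytic selenium dioxide, O=[Se]=O)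
Why: Riley oxidation should again select the (E)-methyl group of the terminal trisubstituted alkene, the C3=C4 alkene being deactivated by its two allylic silyloxy groups, and give the (E)-C7=C8 allylic alcohol.

Step 12
Reactants: 17 (2E,6Z)-8-[(tert-butyldimethylsilyl)oxy]-6-{[(tert-butyldiphenylsilyl)oxy]methyl}-2-methylocta-2,6-dien-1-ol
Product: 18 (2E,6Z)-1-bromo-8-[(tert-butyldimethylsilyl)oxy]-6-{[(tert-butyldiphenylsilyl)oxy]methyl}-2-methylocta-2,6-diene (west fragment)
Conditions: CBr4, PPh3, 2,6-lutidine, CH2Cl2, −20 °C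
Reagents that add atoms: carbon tetrabromide, BrC(Br)(Br)Br
Why: The Appel reaction should convert the primary allylic alcohol into the bromide by SN2 displacement of the oxyphosphonium ion without allylic transposition.

Step 13
Reactants: 7 east fragment alcohol; 18 west fragment bromide
Product: 20 C25 hydroxy sulfone (C9–C10 coupled; both epimers at the sulfonyl-bearing carbon), via dilithio sulfone 19 (not isolated)
Conditions: n-BuLi (2.1 equiv), THF/DMPU, −78 °C; then 18, −78 → −40 °C
Reagents that add atoms: none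
Why: Julia-type alkylation, in which the α-sulfonyl allyl carbanion of the dianion attacks the primary allylic bromide by SN2 through its α-carbon, should join C9 to C10, the lithium alkoxide being far less nucleophilic at −78 °C.

Step 14
Reactants: 20 C25 hydroxy sulfone
Product: 21 (5S,6E,10Z,14E,18Z)-20-[(tert-butyldimethylsilyl)oxy]-18-{[(tert-butyldiphenylsilyl)oxy]methyl}-2,6,10,14-tetramethylicosa-2,6,10,14,18-pentaen-5-ol
Conditions: LiBHEt3, PdCl2(dppp) (5 mol %), THF, 0 °C
Reagents that add atoms: none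
Why: Palladium-catalysed reductive desulfonylation should reduce the π-allylpalladium complex of the allylic sulfone with hydride at the less substituted terminus C10, keeping the C11=C12 double bond in place and, with the bidentate dppp ligand, in its (Z)-geometry.

Step 15
Reactants: 21 C25 alcohol
Product: 22 S-[(5R,6E,10Z,14E,18Z)-20-[(tert-butyldimethylsilyl)oxy]-18-{[(tert-butyldiphenylsilyl)oxy]methyl}-2,6,10,14-tetramethylicosa-2,6,10,14,18-pentaen-5-yl] ethanethioate
Conditions: PPh3, DIAD, AcSH, THF, 0 °C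
Reagents that add atoms: thioacetic acid, CC(=O)S
Why: The Mitsunobu reaction with thioacetic acid should substitute the only free hydroxyl group by SN2 with inversion and so give the (R)-configured C2'–S centre needed for the chirality transfer.

Step 16
Reactants: 22 C25 thioacetate
Product: 23 S-[(5R,6E,10Z,14E,18Z)-18-{[(tert-butyldiphenylsilyl)oxy]methyl}-20-hydroxy-2,6,10,14-tetramethylicosa-2,6,10,14,18-pentaen-5-yl] ethanethioate
Conditions: CSA (cat.), MeOH/CH2Cl2, 0 °C
Reagents that add atoms: none
Why: Acid-catalysed methanolysis should cleave the primary TBS ether much faster than the TBDPS ether and leave the thioester intact.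

Step 17
Reactants: 23 C2 alcohol
Product: 24 S-[(5R,6E,10Z,14E,18Z)-20-chloro-18-{[(tert-butyldiphenylsilyl)oxy]methyl}-2,6,10,14-tetramethylicosa-2,6,10,14,18-pentaen-5-yl] ethanethioate
Conditions: MsCl, 2,4,6-collidine, LiCl, DMF, 0 °C
Reagents that add atoms: lithium chloride, [Li+].[Cl-]
Why: In situ mesylation and SN2 chloride displacement should convert the primary allylic alcohol into the allylic chloride without transposition, the thioester being inert.

Step 18
Reactants: 24 C2 chloride
Product: 26 (2R,3E,7Z,11E,15Z)-15-{[(tert-butyldiphenylsilyl)oxy]methyl}-3,7,11-trimethyl-2-(3-methylbut-2-en-1-yl)-1-thiacycloheptadeca-3,7,11,15-tetraene, via potassium thiolate 25 (not isolated)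
Conditions: K2CO3, degassed MeOH/THF, syringe-pump addition (final 1 mM), rt
Reagents that add atoms: none
Why: Methanolysis of the thioester frees the thiolate, whose intramolecular SN2 attack (exo-tet) on the primary allylic chloride under high dilution should close the 17-membered thiacycle without touching the C2' stereocentre.

Step 19
Reactants: 26 17-membered thiacycle
Product: 29 tert-butyl({(1Z,4S,7Z,11E)-7,11-dimethyl-4-[(2E)-6-methylhepta-2,5-dien-2-yl]-3-(methylsulfanyl)cyclotetradeca-1,7,11-trien-1-yl}methoxy)diphenylsilane, via sulfonium triflate 27 (not isolated), via sulfonium ylide 28 (not isolated)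
Conditions: MeOTf, CH2Cl2, −40 → −10 °C; then KOtBu, THF, −78 → −40 °C
Reagents that add atoms: methyl trifluoromethanesulfonate, COS(=O)(=O)C(F)(F)F
Why: Proposed new method: S-methylation of 26 gives the bis-allylic sulfonium salt 27, tert-butoxide removes the most acidic proton (ring C2–H, primary, α to S+ and allylic to C3=C4) to give ylide 28, and the ylide carbon C2 bonds to C1 while the S–C2' bond breaks in a concerted five-centre, six-electron [2,3]-sigmatropic shift across the C2'–C1'=C1 allyl unit. The closest known reactions are the [2,3] shift of acyclic bis-allylic S-methylsulfonium ylides used for head-to-tail couplings of allylic terpenoid units and the [2,3]-Wittig ring contraction of 17-membered allylic ethers to 14-membered carbocycles; the sulfonium-ylide version run as a macrocyclic ring contraction is, as far as is known, without precedent. The 14-membered carbocycle is closed by ring contraction (17 → 14): C1 and C2 are already held together by the sulfur bridge, so the closure is an intramolecular five-membered envelope process and not an end-to-end cyclisation. The C1 stereocentre is set by suprafacial 1,3-chirality transfer from the (R)-configured C2': with the C3' methylene pseudo-equatorial (outside) in the envelope, C2 is delivered to the face of the (E)-C1=C1' alkene that gives the target configuration at C1 (R in 31, formally 4S in 29 because the sulfur-bearing C2 outranks C1') and the new C1'=C2' alkene is formed (E), while the sulfur-bearing C2 centre is formed without control and is erased in step 21. The step needs ylide formation at C2 rather than at C2'–H or S–CH3, and a [2,3] shift that outruns [1,2] shift, β-elimination and ionisation of the sulfonium salt; the higher kinetic acidity of the unhindered primary allylic α-CH2 group, the low temperature and the high rate of allyl-ylide rearrangement are relied on for this, and the alternative envelope (C3' inside) would give a separable (Z)-alkene isomer and not the enantiomer.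

Step 20
Reactants: 29 14-membered ring silyl ether
Product: 30 {(1Z,4S,7Z,11E)-7,11-dimethyl-4-[(2E)-6-methylhepta-2,5-dien-2-yl]-3-(methylsulfanyl)cyclotetradeca-1,7,11-trien-1-yl}methanol
Conditions: TBAF, THF, 0 °C → rt
Reagents that add atoms: none
Why: Fluoride-mediated desilylation frees the primary alcohol, which must be present as its alkoxide in the last step so that no 1,4-reductive elimination across C2–C3=C4–CH2O can occur.

Step 21
Reactants: 30 methylsulfanyl alcohol
Product: 31 {(1Z,4R,7Z,11E)-7,11-dimethyl-4-[(2E)-6-methylhepta-2,5-dien-2-yl]cyclotetradeca-1,7,11-trien-1-yl}methanol (target)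
Conditions: Li, EtNH2/THF, −78 °C; then aqueous work-up
Reagents that add atoms: none
Why: Dissolving-metal reduction should cleave the allylic C–S bond and the resulting allyl anion should be protonated at its less substituted terminus C2, keeping the C3=C4 alkene in place (reductive desulfurisation of an allylic sulfide).

**Compound list**

1 | nerol, (2Z)-3,7-dimethylocta-2,6-dien-1-ol | CC(C)=CCC/C(C)=C\CO | starting material
2 | neryl bromide, (2Z)-1-bromo-3,7-dimethylocta-2,6-diene | CC(C)=CCC/C(C)=C\CBr | intermediate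
3 | neryl phenyl sulfone, {[(2Z)-3,7-dimethylocta-2,6-dien-1-yl]sulfonyl}benzene | CC(C)=CCC/C(C)=C\CS(=O)(=O)c1ccccc1 | intermediate
4 | (2E,6Z)-2,6-dimethyl-8-(phenylsulfonyl)octa-2,6-dien-1-ol | OC/C(C)=C/CC/C(C)=C\CS(=O)(=O)c1ccccc1 | intermediate
5 | (2E,6Z)-2,6-dimethyl-8-(phenylsulfonyl)octa-2,6-dienal | O=C/C(C)=C/CC/C(C)=C\CS(=O)(=O)c1ccccc1 | intermediate
6 | (4S,5E,9Z)-5,9-dimethyl-11-(phenylsulfonyl)undeca-1,5,9-trien-4-ol | C=CC[C@H](O)/C(C)=C/CC/C(C)=C\CS(=O)(=O)c1ccccc1 | intermediate
7 | (5S,6E,10Z)-2,6,10-trimethyl-12-(phenylsulfonyl)dodeca-2,6,10-trien-5-ol | CC(C)=CC[C@H](O)/C(C)=C/CC/C(C)=C\CS(=O)(=O)c1ccccc1 | intermediate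
8 | tert-butyl(diphenyl)(prop-2-yn-1-yloxy)silane | C#CCO[Si](c1ccccc1)(c1ccccc1)C(C)(C)C | starting material
9 | lithium acetylide of 8 | [Li]C#CCO[Si](c1ccccc1)(c1ccccc1)C(C)(C)C | intermediate
10 | methyl 4-[(tert-butyldiphenylsilyl)oxy]but-2-ynoate | COC(=O)C#CCO[Si](c1ccccc1)(c1ccccc1)C(C)(C)C | intermediate
11 | 5-bromo-2-methylpent-2-ene | CC(C)=CCCBr | starting material
12 | (4-methylpent-3-en-1-yl)magnesium bromide | CC(C)=CCC[Mg]Br | intermediate
13 | (4-methylpent-3-en-1-yl)copper (magnesium bromide complex) | CC(C)=CCC[Cu] | intermediate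
14 | methyl (2Z)-3-{[(tert-butyldiphenylsilyl)oxy]methyl}-7-methylocta-2,6-dienoate | COC(=O)/C=C(/CCC=C(C)C)CO[Si](c1ccccc1)(c1ccccc1)C(C)(C)C | intermediate
15 | (2Z)-3-{[(tert-butyldiphenylsilyl)oxy]methyl}-7-methylocta-2,6-dien-1-ol | OC/C=C(/CCC=C(C)C)CO[Si](c1ccccc1)(c1ccccc1)C(C)(C)C | intermediate
16 | (2Z)-1-[(tert-butyldimethylsilyl)oxy]-3-{[(tert-butyldiphenylsilyl)oxy]methyl}-7-methylocta-2,6-diene | CC(C)=CCC/C(CO[Si](c1ccccc1)(c1ccccc1)C(C)(C)C)=C/CO[Si](C)(C)C(C)(C)C | intermediate
17 | (2E,6Z)-8-[(tert-butyldimethylsilyl)oxy]-6-{[(tert-butyldiphenylsilyl)oxy]methyl}-2-methylocta-2,6-dien-1-ol | OC/C(C)=C/CC/C(CO[Si](c1ccccc1)(c1ccccc1)C(C)(C)C)=C/CO[Si](C)(C)C(C)(C)C | intermediate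
18 | (2E,6Z)-1-bromo-8-[(tert-butyldimethylsilyl)oxy]-6-{[(tert-butyldiphenylsilyl)oxy]methyl}-2-methylocta-2,6-diene | BrC/C(C)=C/CC/C(CO[Si](c1ccccc1)(c1ccccc1)C(C)(C)C)=C/CO[Si](C)(C)C(C)(C)C | intermediate
19 | O,C-dilithio derivative of 7 (lithium alkoxide, α-lithio sulfone) | CC(C)=CC[C@H](O[Li])/C(C)=C/CC/C(C)=C\C([Li])S(=O)(=O)c1ccccc1 | intermediate
20 | (5S,6E,10Z,14E,18Z)-20-[(tert-butyldimethylsilyl)oxy]-18-{[(tert-butyldiphenylsilyl)oxy]methyl}-2,6,10,14-tetramethyl-12-(phenylsulfonyl)icosa-2,6,10,14,18-pentaen-5-ol (both C12 epimers) | CC(C)=CC[C@H](O)/C(C)=C/CC/C(C)=C\C(C/C(C)=C/CC/C(CO[Si](c1ccccc1)(c1ccccc1)C(C)(C)C)=C/CO[Si](C)(C)C(C)(C)C)S(=O)(=O)c1ccccc1 | intermediate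
21 | (5S,6E,10Z,14E,18Z)-20-[(tert-butyldimethylsilyl)oxy]-18-{[(tert-butyldiphenylsilyl)oxy]methyl}-2,6,10,14-tetramethylicosa-2,6,10,14,18-pentaen-5-ol | CC(C)=CC[C@H](O)/C(C)=C/CC/C(C)=C\CC/C(C)=C/CC/C(CO[Si](c1ccccc1)(c1ccccc1)C(C)(C)C)=C/CO[Si](C)(C)C(C)(C)C | intermediate
22 | S-[(5R,6E,10Z,14E,18Z)-20-[(tert-butyldimethylsilyl)oxy]-18-{[(tert-butyldiphenylsilyl)oxy]methyl}-2,6,10,14-tetramethylicosa-2,6,10,14,18-pentaen-5-yl] ethanethioate | CC(C)=CC[C@@H](SC(C)=O)/C(C)=C/CC/C(C)=C\CC/C(C)=C/CC/C(CO[Si](c1ccccc1)(c1ccccc1)C(C)(C)C)=C/CO[Si](C)(C)C(C)(C)C | intermediate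
23 | S-[(5R,6E,10Z,14E,18Z)-18-{[(tert-butyldiphenylsilyl)oxy]methyl}-20-hydroxy-2,6,10,14-tetramethylicosa-2,6,10,14,18-pentaen-5-yl] ethanethioate | CC(C)=CC[C@@H](SC(C)=O)/C(C)=C/CC/C(C)=C\CC/C(C)=C/CC/C(CO[Si](c1ccccc1)(c1ccccc1)C(C)(C)C)=C/CO | intermediate
24 | S-[(5R,6E,10Z,14E,18Z)-20-chloro-18-{[(tert-butyldiphenylsilyl)oxy]methyl}-2,6,10,14-tetramethylicosa-2,6,10,14,18-pentaen-5-yl] ethanethioate | CC(C)=CC[C@@H](SC(C)=O)/C(C)=C/CC/C(C)=C\CC/C(C)=C/CC/C(CO[Si](c1ccccc1)(c1ccccc1)C(C)(C)C)=C/CCl | intermediate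
25 | potassium (5R,6E,10Z,14E,18Z)-20-chloro-18-{[(tert-butyldiphenylsilyl)oxy]methyl}-2,6,10,14-tetramethylicosa-2,6,10,14,18-pentaene-5-thiolate | CC(C)=CC[C@@H]([S-])/C(C)=C/CC/C(C)=C\CC/C(C)=C/CC/C(CO[Si](c1ccccc1)(c1ccccc1)C(C)(C)C)=C/CCl.[K+] | intermediate
26 | (2R,3E,7Z,11E,15Z)-15-{[(tert-butyldiphenylsilyl)oxy]methyl}-3,7,11-trimethyl-2-(3-methylbut-2-en-1-yl)-1-thiacycloheptadeca-3,7,11,15-tetraene | CC(C)=CC[C@H]1SC/C=C(\CO[Si](c2ccccc2)(c2ccccc2)C(C)(C)C)CC/C=C(\C)CC/C=C(/C)CC/C=C1\C | intermediate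
27 | (2R,3E,7Z,11E,15Z)-15-{[(tert-butyldiphenylsilyl)oxy]methyl}-1,3,7,11-tetramethyl-2-(3-methylbut-2-en-1-yl)-1-thiacycloheptadeca-3,7,11,15-tetraen-1-ium trifluoromethanesulfonate (both configurations at sulfur) | CC(C)=CC[C@H]1[S+](C)C/C=C(\CO[Si](c2ccccc2)(c2ccccc2)C(C)(C)C)CC/C=C(\C)CC/C=C(/C)CC/C=C1\C.[O-]S(=O)(=O)C(F)(F)F | intermediate
28 | sulfonium ylide of 27 (carbanion at ring C17 of the thiacycle, the CH between S and the CH2OTBDPS-bearing alkene) | CC(C)=CC[C@H]1[S+](C)[CH-]/C=C(\CO[Si](c2ccccc2)(c2ccccc2)C(C)(C)C)CC/C=C(\C)CC/C=C(/C)CC/C=C1\C | intermediate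
29 | tert-butyl({(1Z,4S,7Z,11E)-7,11-dimethyl-4-[(2E)-6-methylhepta-2,5-dien-2-yl]-3-(methylsulfanyl)cyclotetradeca-1,7,11-trien-1-yl}methoxy)diphenylsilane (both C3 epimers) | CC(C)=CC/C=C(\C)[C@H]1C(SC)/C=C(\CO[Si](c2ccccc2)(c2ccccc2)C(C)(C)C)CC/C=C(\C)CC/C=C(/C)CC1 | intermediate
30 | {(1Z,4S,7Z,11E)-7,11-dimethyl-4-[(2E)-6-methylhepta-2,5-dien-2-yl]-3-(methylsulfanyl)cyclotetradeca-1,7,11-trien-1-yl}methanol (both C3 epimers) | CC(C)=CC/C=C(\C)[C@H]1C(SC)/C=C(\CO)CC/C=C(\C)CC/C=C(/C)CC1 | intermediate
31 | {(1Z,4R,7Z,11E)-7,11-dimethyl-4-[(2E)-6-methylhepta-2,5-dien-2-yl]cyclotetradeca-1,7,11-trien-1-yl}methanol | CC(C)=CC/C=C(\C)[C@H]1C/C=C(\CO)CC/C=C(\C)CC/C=C(/C)CC1 | target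

**Step count and risks**

Total steps: 21. Longest linear sequence: 15 steps (steps 1–6 and 13–21; the branch through steps 7–12 is equally long).

Step 19 (Proposed new method). The base may deprotonate C2'–H or S–CH3 instead of C2–H, which would give other [2,3] products or racemise C2' by reversible deprotonation. The secondary allylic sulfonium salt may also ionise or undergo β-elimination, and the envelope with C3' inside would give the (Z)-side-chain alkene. The fallback uses known chemistry, sets out from 7 and 17 and returns at 29: the ylide shift is run on an acyclic bis-allylic sulfonium salt, and the 14-membered ring is closed afterwards at C9–C10 by intramolecular alkylation of the sulfone-stabilised allyl anion. Alcohol 7 would be converted by a Mitsunobu reaction (PPh3, DIAD, AcSH) into the east-fragment (R)-thioacetate F1. Alcohol 17 would be acylated (PivCl, pyridine) to the C9 pivalate F2, its TBS ether methanolysed (CSA, MeOH) to the C2 alcohol F3, and this converted (MsCl, collidine, LiCl) into the C2 allylic chloride F4. K2CO3 in MeOH would free the thiolate of F1 in the presence of F4 and give the acyclic bis-allylic sulfide F5. MeOTf and then KOtBu at −78 °C would effect the ylide [2,3] shift to the C1–C2 coupled methyl sulfide F6, with the same chirality transfer from C2' to C1. DIBAL-H would remove the pivalate to give the C9 alcohol F7, an Appel reaction would give the C9 bromide F8, and LiHMDS in THF under high dilution would close the ring to the macrocyclic C10 sulfone F9. LiBHEt3 with PdCl2(dppp) would then remove the sulfonyl group to give 29.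

Step 21. The allyl anion may be protonated at C4 (double-bond transposition), the C3=C4 geometry may be lost at the allyl radical or anion stage, and the lithium amide may isomerise the skipped diene of the side chain. The fallback sets out from 29 and returns at 31 and replaces electron transfer by palladium-hydride chemistry: the sulfide would be oxidised with H2O2 and catalytic ammonium heptamolybdate in EtOH to the methyl sulfone F10. LiBHEt3 with PdCl2(dppp) would deliver hydride to C2 of the π-allyl complex to give the desulfurised silyl ether F11, and TBAF would give 31.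

Step 3. The allylic oxidation may stall at partial conversion, over-oxidise to the enal or acid, or attack other allylic positions, on the first oxidation of the longest sequence. The fallback sets out from 3 and returns at 5 and builds the enal by cleavage and olefination instead of C–H oxidation: mCPBA would epoxidise the more electron-rich terminal alkene to the terminal epoxide F12. Periodic acid would cleave it to the C1 aldehyde F13, and a Wittig reaction with 2-(triphenylphosphoranylidene)propanal would give (E)-enal 5 directly.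

**Further compounds**

F1 | step 19 | S-[(5R,6E,10Z)-2,6,10-trimethyl-12-(phenylsulfonyl)dodeca-2,6,10-trien-5-yl] ethanethioate | CC(C)=CC[C@@H](SC(C)=O)/C(C)=C/CC/C(C)=C\CS(=O)(=O)c1ccccc1
F2 | step 19 | (2E,6Z)-8-[(tert-butyldimethylsilyl)oxy]-6-{[(tert-butyldiphenylsilyl)oxy]methyl}-2-methylocta-2,6-dien-1-yl 2,2-dimethylpropanoate | CC(C)(C)C(=O)OC/C(C)=C/CC/C(CO[Si](c1ccccc1)(c1ccccc1)C(C)(C)C)=C/CO[Si](C)(C)C(C)(C)C
F3 | step 19 | (2E,6Z)-6-{[(tert-butyldiphenylsilyl)oxy]methyl}-8-hydroxy-2-methylocta-2,6-dien-1-yl 2,2-dimethylpropanoate | CC(C)(C)C(=O)OC/C(C)=C/CC/C(CO[Si](c1ccccc1)(c1ccccc1)C(C)(C)C)=C/CO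
F4 | step 19 | (2E,6Z)-8-chloro-6-{[(tert-butyldiphenylsilyl)oxy]methyl}-2-methylocta-2,6-dien-1-yl 2,2-dimethylpropanoate | CC(C)(C)C(=O)OC/C(C)=C/CC/C(CO[Si](c1ccccc1)(c1ccccc1)C(C)(C)C)=C/CCl
F5 | step 19 | acyclic bis-allylic sulfide joining C2' of the (R)-configured phenylsulfonyl fragment to C2 of the pivalate fragment | CC(C)=CC[C@@H](SC/C=C(\CO[Si](c1ccccc1)(c1ccccc1)C(C)(C)C)CC/C=C(\C)COC(=O)C(C)(C)C)/C(C)=C/CC/C(C)=C\CS(=O)(=O)c1ccccc1
F6 | step 19 | acyclic C1–C2 coupled methyl sulfide with C10 phenylsulfonyl and C9 pivalate termini (C2 epimers) | CC(C)=CC/C=C(\C)[C@H](CC/C(C)=C\CS(=O)(=O)c1ccccc1)C(SC)/C=C(\CO[Si](c1ccccc1)(c1ccccc1)C(C)(C)C)CC/C=C(\C)COC(=O)C(C)(C)C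
F7 | step 19 | C9 primary allylic alcohol from F6 | CC(C)=CC/C=C(\C)[C@H](CC/C(C)=C\CS(=O)(=O)c1ccccc1)C(SC)/C=C(\CO[Si](c1ccccc1)(c1ccccc1)C(C)(C)C)CC/C=C(\C)CO
F8 | step 19 | C9 allylic bromide from F7 | CC(C)=CC/C=C(\C)[C@H](CC/C(C)=C\CS(=O)(=O)c1ccccc1)C(SC)/C=C(\CO[Si](c1ccccc1)(c1ccccc1)C(C)(C)C)CC/C=C(\C)CBr
F9 | step 19 | 14-membered ring bearing phenylsulfonyl at C10 and methylsulfanyl at C2 (C10 phenylsulfonyl derivative of 29) | CC(C)=CC/C=C(\C)[C@H]1C(SC)/C=C(\CO[Si](c2ccccc2)(c2ccccc2)C(C)(C)C)CC/C=C(\C)CC(S(=O)(=O)c2ccccc2)/C=C(/C)CC1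
F10 | step 21 | methyl sulfone of 29 (methylsulfonyl at ring C2) | CC(C)=CC/C=C(\C)[C@H]1C(S(C)(=O)=O)/C=C(\CO[Si](c2ccccc2)(c2ccccc2)C(C)(C)C)CC/C=C(\C)CC/C=C(/C)CC1
F11 | step 21 | tert-butyldiphenylsilyl ether of 31 | CC(C)=CC/C=C(\C)[C@H]1C/C=C(\CO[Si](c2ccccc2)(c2ccccc2)C(C)(C)C)CC/C=C(\C)CC/C=C(/C)CC1
F12 | step 3 | 2,2-dimethyl-3-[(3Z)-3-methyl-5-(phenylsulfonyl)pent-3-en-1-yl]oxirane | CC1(C)OC1CC/C(C)=C\CS(=O)(=O)c1ccccc1
F13 | step 3 | (4Z)-4-methyl-6-(phenylsulfonyl)hex-4-enal | O=CCC/C(C)=C\CS(=O)(=O)c1ccccc1
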